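The route rests on disconnecting ring C at the C4–C4a aryl ketone bond. A one-flask ester unmasking and intramolecular Friedel–Crafts acylation turns an open-chain (S)-3-aryl-3-aryloxypropanoate, made by Mitsunobu inversion from symmetric 2-bromo-5-methoxyresorcinol, into the 8-bromoflavanone. The step exploits that C4a, lying between O1 and the C5 methoxy group of phloroglucinol-type ring A, is the only carbon the O1–C2–C3 tether can reach once C8 carries bromine; the C2 stereocentre is untouched. The same bromine then serves as the handle for a late Negishi union with the (R)-configured hydrated lavandulyl side chain, built by Evans deconjugative alkylation.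

Key step: step 9

Remark: flavanone numbering is used (O1, C2, C3, C4, C4a, C5–C8, C8a; ring B primed); compounds 1, 6, 8, 16, 17 and 20 are taken as commercial.

Step 1
Reactants: 1 5-methoxybenzene-1,3-diol
Product: 2 1-methoxy-3,5-bis(methoxymethoxy)benzene
Conditions: MOMCl, K2CO3, acetone, 0 °C → rt
Reagents that add atoms: chloromethyl methyl ether, COCCl
Why: Williamson-type O-alkylation of the two equivalent phenols gives the bis-MOM ether, whose acetal oxygens are the directing groups for the next step.

Step 2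
Reactants: 2 1-methoxy-3,5-bis(methoxymethoxy)benzene
Product: 4 2-bromo-5-methoxy-1,3-bis(methoxymethoxy)benzene, via aryllithium 3 (not isolated)
Conditions: n-BuLi, THF, 0 °C; then BrCCl2CCl2Br, −78 °C → rt
Reagents that add atoms: 1,2-dibromo-1,1,2,2-tetrachloroethane, BrC(Cl)(Cl)C(Cl)(Cl)Br
Why: Directed ortho-metalation removes the proton between the two chelating MOM ethers in preference to those next to the weaker methoxy director, and bromine transfer to the aryllithium then fixes the halogen at the future C8.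

Step 3
Reactants: 4 2-bromo-5-methoxy-1,3-bis(methoxymethoxy)benzene
Product: 5 2-bromo-5-methoxybenzene-1,3-diol
Conditions: HCl (cat.), MeOH, 40 °C
Reagents that add atoms: none
Why: Acid-catalysed acetal exchange with methanol frees both phenols, giving a symmetric resorcinol whose two OH groups are equivalent, so either may become O1 and the other O7.

Step 4
Reactants: 6 4-hydroxy-2-methoxybenzaldehyde
Product: 7 4-formyl-3-methoxyphenyl acetate
Conditions: Ac2O, pyridine, CH2Cl2, 0 °C → rt
Reagents that add atoms: acetic anhydride, CC(=O)OC(C)=O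
Why: O-Acylation of the phenol makes O4' a poorer donor, which later protects the benzylic C2–O1 bond against ionisation.

Step 5
Reactants: 7 4-formyl-3-methoxyphenyl acetate; 8 tert-butyl diazoacetate
Product: 9 tert-butyl 3-[4-(acetyloxy)-2-methoxyphenyl]-3-oxopropanoate
Conditions: SnCl2 (10 mol%), CH2Cl2, rt
Reagents that add atoms: none
Why: Roskamp reaction, in which the SnCl2-activated aldehyde adds the diazo ester and a 1,2-hydride shift with loss of dinitrogen gives the β-keto ester directly.

Step 6
Reactants: 9 tert-butyl 3-[4-(acetyloxy)-2-methoxyphenyl]-3-oxopropanoate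
Product: 10 tert-butyl (3R)-3-[4-(acetyloxy)-2-methoxyphenyl]-3-hydroxypropanoate
Conditions: RuCl[(R,R)-TsDPEN](p-cymene) (1 mol%), HCO2H–Et3N (5:2), rt
Reagents that add atoms: none
Why: Noyori asymmetric transfer hydrogenation of the aryl ketone, in which the (R,R)-diamine complex is expected to deliver hydride to the face giving the (R)-carbinol through the usual aryl CH–π transition state, as for acetophenone-type ketones.

Step 7
Reactants: 10 tert-butyl (3R)-3-[4-(acetyloxy)-2-methoxyphenyl]-3-hydroxypropanoate; 5 2-bromo-5-methoxybenzene-1,3-diol (2.5 equiv, excess recovered)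
Product: 11 tert-butyl (3S)-3-[4-(acetyloxy)-2-methoxyphenyl]-3-(2-bromo-3-hydroxy-5-methoxyphenoxy)propanoate
Conditions: PPh3, DIAD, THF, 0 °C → rt
Reagents that add atoms: none
Why: Mitsunobu etherification, in which the acidic bromophenol displaces the alkoxyphosphonium group by SN2 with inversion (3R to 3S, the future C2), while the symmetry of 5 and its use in excess make mono-etherification the main outcome.

Step 8
Reactants: 11 tert-butyl (3S)-3-[4-(acetyloxy)-2-methoxyphenyl]-3-(2-bromo-3-hydroxy-5-methoxyphenoxy)propanoate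
Product: 12 tert-butyl (3S)-3-[3-(acetyloxy)-2-bromo-5-methoxyphenoxy]-3-[4-(acetyloxy)-2-methoxyphenyl]propanoate
Conditions: Ac2O, pyridine, CH2Cl2, rt
Reagents that add atoms: acetic anhydride, CC(=O)OC(C)=O
Why: O-Acylation of the remaining phenol masks the future 7-OH, which would otherwise be acylated in step 9 and would protonate the organozinc reagent in step 16.

Step 9
Reactants: 12 tert-butyl (3S)-3-[3-(acetyloxy)-2-bromo-5-methoxyphenoxy]-3-[4-(acetyloxy)-2-methoxyphenyl]propanoate
Product: 15 (2S)-7-(acetyloxy)-2-[4-(acetyloxy)-2-methoxyphenyl]-8-bromo-5-methoxy-2,3-dihydro-4H-chromen-4-one, via carboxylic acid 13 (not isolated), via mixed trifluoroacetic anhydride 14 (not isolated)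
Conditions: TFA, CH2Cl2, 0 °C → rt; then TFAA, CH2Cl2 (0.02 M), 0 °C → rt
Reagents that add atoms: none
Why: TFA cleaves the tert-butyl ester by alkyl–oxygen fission (isobutene lost) to acid 13, TFAA converts this into mixed anhydride 14, and its activated carbonyl (or the derived acylium ion) is attacked by C4a of ring A before loss of a proton restores the arene. The closest known reaction type is the intramolecular Friedel–Crafts acylation of 3-aryloxypropanoic acids to chroman-4-ones. Ring C closes in a 6-exo-trig mode through the O1–C2–C3 tether. No stereocentre is formed; C2 keeps its S configuration because no bond to it is broken, and the 4'-acetate keeps the benzylic C2–O1 bond from ionising in acid. Regioselectivity is secured by the substrate: C8 is blocked by bromine, C6 is para to O1 and out of reach, and C6' of ring B is meta to both of its oxygen substituents, so indanone formation is disfavoured. High dilution is used so that intermolecular acylation at C6 does not compete.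

Step 10
Reactants: 16 (4S)-4-benzyl-1,3-oxazolidin-2-one; 17 3-methylbut-2-enoyl chloride
Product: 19 (4S)-4-benzyl-3-(3-methylbut-2-enoyl)-1,3-oxazolidin-2-one, via lithiated oxazolidinone 18 (not isolated)
Conditions: n-BuLi, THF, −78 °C; then 17, −78 → 0 °C
Reagents that add atoms: none
Why: N-Acylation of the lithium salt of the Evans oxazolidinone at low temperature, which avoids the vinylketene pathway that amine bases open for this acid chloride.

Step 11
Reactants: 19 (4S)-4-benzyl-3-(3-methylbut-2-enoyl)-1,3-oxazolidin-2-one; 20 1-bromo-3-methylbut-2-ene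
Product: 22 (4S)-4-benzyl-3-[(2S)-5-methyl-2-(prop-1-en-2-yl)hex-4-enoyl]-1,3-oxazolidin-2-one, via sodium dienolate 21 (not isolated)
Conditions: NaN(SiMe3)2, THF, −78 °C; then 20, −78 → −40 °C
Reagents that add atoms: none
Why: Evans asymmetric alkylation in its deconjugative form, in which γ-deprotonation gives the chelated Z-dienolate that is alkylated at the α-carbon on the face away from the benzyl group, setting the (S)-centre and unveiling the isopropenyl group in one step.

Step 12
Reactants: 22 (4S)-4-benzyl-3-[(2S)-5-methyl-2-(prop-1-en-2-yl)hex-4-enoyl]-1,3-oxazolidin-2-one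
Product: 23 (4S)-4-benzyl-3-{(2S)-2-[(3,3-dimethyloxiran-2-yl)methyl]-3-methylbut-3-enoyl}-1,3-oxazolidin-2-one (both oxirane epimers)
Conditions: mCPBA (1.05 equiv), NaHCO3, CH2Cl2, 0 °C
Reagents that add atoms: 3-chloroperoxybenzoic acid, OOC(=O)c1cccc(Cl)c1
Why: Prilezhaev epoxidation is chemoselective for the electron-rich trisubstituted alkene over the 1,1-disubstituted one next to the acyl-bearing carbon, and the new oxirane centre is left uncontrolled because it becomes a CH2 group in step 13.

Step 13
Reactants: 23 (4S)-4-benzyl-3-{(2S)-2-[(3,3-dimethyloxiran-2-yl)methyl]-3-methylbut-3-enoyl}-1,3-oxazolidin-2-one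
Product: 24 (2S)-5-methyl-2-(prop-1-en-2-yl)hexane-1,5-diol
Conditions: LiAlH4 (excess), THF, 0 °C → rt
Reagents that add atoms: none
Why: Hydride reduction cleaves the exocyclic imide carbonyl to the primary alcohol with release of the auxiliary and opens the epoxide at its less substituted carbon to the tertiary alcohol, without touching the α-stereocentre.

Step 14
Reactants: 24 (2S)-5-methyl-2-(prop-1-en-2-yl)hexane-1,5-diol
Product: 25 (5S)-5-(iodomethyl)-2,6-dimethylhept-6-en-2-ol
Conditions: PPh3, imidazole, I2, CH2Cl2, 0 °C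
Reagents that add atoms: iodine, II
Why: Appel-type iodination (Garegg–Samuelsson conditions) converts only the primary alcohol, since the tertiary alcohol cannot be displaced by SN2 and the preformed phosphine–iodine complex leaves no free iodine for the alkene.

Step 15
Reactants: 25 (5S)-5-(iodomethyl)-2,6-dimethylhept-6-en-2-ol
Product: 26 triethyl{[(5S)-5-(iodomethyl)-2,6-dimethylhept-6-en-2-yl]oxy}silane
Conditions: TESOTf, 2,6-lutidine, CH2Cl2, −78 → 0 °C
Reagents that add atoms: triethylsilyl trifluoromethanesulfonate, CC[Si](CC)(CC)OS(=O)(=O)C(F)(F)F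
Why: Silylation of the tertiary alcohol removes the acidic proton and the internal nucleophile (tetrahydropyran formation) before the organozinc reagent is made.

Step 16
Reactants: 26 triethyl{[(5S)-5-(iodomethyl)-2,6-dimethylhept-6-en-2-yl]oxy}silane; 15 (2S)-7-(acetyloxy)-2-[4-(acetyloxy)-2-methoxyphenyl]-8-bromo-5-methoxy-2,3-dihydro-4H-chromen-4-one
Product: 28 (2S)-7-(acetyloxy)-2-[4-(acetyloxy)-2-methoxyphenyl]-5-methoxy-8-{(2R)-5-methyl-2-(prop-1-en-2-yl)-5-[(triethylsilyl)oxy]hexyl}-2,3-dihydro-4H-chromen-4-one, via alkylzinc iodide 27 (not isolated)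
Conditions: Zn dust, LiCl, THF, 40 °C; then 15, Pd(OAc)2 (5 mol%), SPhos (10 mol%), THF, rt → 50 °C
Reagents that add atoms: none
Why: LiCl-assisted zinc insertion into the primary iodide followed by Negishi coupling, which tolerates the ketone and the aryl acetates, does not involve the β-stereocentre (its descriptor changes from S to R only through CIP priorities) and uses a bulky biarylphosphine to drive oxidative addition at the hindered C8–Br bond and rapid reductive elimination.

Step 17
Reactants: 28 (2S)-7-(acetyloxy)-2-[4-(acetyloxy)-2-methoxyphenyl]-5-methoxy-8-{(2R)-5-methyl-2-(prop-1-en-2-yl)-5-[(triethylsilyl)oxy]hexyl}-2,3-dihydro-4H-chromen-4-one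
Product: 30 (2S)-7-hydroxy-2-(4-hydroxy-2-methoxyphenyl)-8-[(2R)-5-hydroxy-5-methyl-2-(prop-1-en-2-yl)hexyl]-5-methoxy-2,3-dihydro-4H-chromen-4-one, via tertiary alcohol diacetate 29 (not isolated)
Conditions: HF·pyridine, pyridine, THF, 0 °C → rt; NaHCO3 quench; then NH4OAc, MeOH–H2O (4:1), rt
Reagents that add atoms: none
Why: Fluoride cleaves the tertiary silyl ether and ammonium-acetate-promoted methanolysis then removes both aryl acetates under near-neutral conditions that avoid acid-induced reactions of the isopropenyl group and base-induced ring opening of the flavanone, which would racemise C2.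

Compound list
1 | 5-methoxybenzene-1,3-diol | COc1cc(O)cc(O)c1 | starting material
2 | 1-methoxy-3,5-bis(methoxymethoxy)benzene | COCOc1cc(OC)cc(OCOC)c1 | intermediate
3 | [4-methoxy-2,6-bis(methoxymethoxy)phenyl]lithium | [Li]c1c(OCOC)cc(OC)cc1OCOC | intermediate
4 | 2-bromo-5-methoxy-1,3-bis(methoxymethoxy)benzene | COCOc1cc(OC)cc(OCOC)c1Br | intermediate
5 | 2-bromo-5-methoxybenzene-1,3-diol | COc1cc(O)c(Br)c(O)c1 | intermediate
6 | 4-hydroxy-2-methoxybenzaldehyde | COc1cc(O)ccc1C=O | starting material
7 | 4-formyl-3-methoxyphenyl acetate | COc1cc(OC(C)=O)ccc1C=O | intermediate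
8 | tert-butyl diazoacetate | CC(C)(C)OC(=O)C=[N+]=[N-] | starting material
9 | tert-butyl 3-[4-(acetyloxy)-2-methoxyphenyl]-3-oxopropanoate | COc1cc(OC(C)=O)ccc1C(=O)CC(=O)OC(C)(C)C | intermediate
10 | tert-butyl (3R)-3-[4-(acetyloxy)-2-methoxyphenyl]-3-hydroxypropanoate | COc1cc(OC(C)=O)ccc1[C@H](O)CC(=O)OC(C)(C)C | intermediate
11 | tert-butyl (3S)-3-[4-(acetyloxy)-2-methoxyphenyl]-3-(2-bromo-3-hydroxy-5-methoxyphenoxy)propanoate | COc1cc(O)c(Br)c(O[C@H](c2ccc(OC(C)=O)cc2OC)CC(=O)OC(C)(C)C)c1 | intermediate
12 | tert-butyl (3S)-3-[3-(acetyloxy)-2-bromo-5-methoxyphenoxy]-3-[4-(acetyloxy)-2-methoxyphenyl]propanoate | COc1cc(OC(C)=O)c(Br)c(O[C@H](c2ccc(OC(C)=O)cc2OC)CC(=O)OC(C)(C)C)c1 | intermediate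
13 | (3S)-3-[3-(acetyloxy)-2-bromo-5-methoxyphenoxy]-3-[4-(acetyloxy)-2-methoxyphenyl]propanoic acid | COc1cc(OC(C)=O)c(Br)c(O[C@H](c2ccc(OC(C)=O)cc2OC)CC(=O)O)c1 | intermediate
14 | mixed anhydride of acid 13 and trifluoroacetic acid | COc1cc(OC(C)=O)c(Br)c(O[C@H](c2ccc(OC(C)=O)cc2OC)CC(=O)OC(=O)C(F)(F)F)c1 | intermediate
15 | (2S)-7-(acetyloxy)-2-[4-(acetyloxy)-2-methoxyphenyl]-8-bromo-5-methoxy-2,3-dihydro-4H-chromen-4-one | CC(=O)Oc1cc(OC)c2c(c1Br)O[C@H](c1ccc(OC(C)=O)cc1OC)CC2=O | intermediate
16 | (4S)-4-benzyl-1,3-oxazolidin-2-one | O=C1N[C@@H](Cc2ccccc2)CO1 | starting material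
17 | 3-methylbut-2-enoyl chloride | CC(C)=CC(Cl)=O | starting material
18 | lithium salt (N-lithio) of (4S)-4-benzyl-1,3-oxazolidin-2-one | [Li]N1C(=O)OC[C@@H]1Cc1ccccc1 | intermediate
19 | (4S)-4-benzyl-3-(3-methylbut-2-enoyl)-1,3-oxazolidin-2-one | CC(C)=CC(=O)N1C(=O)OC[C@@H]1Cc1ccccc1 | intermediate
20 | 1-bromo-3-methylbut-2-ene | CC(C)=CCBr | starting material
21 | sodium (Z)-dienolate of imide 19 | C=C(C)/C=C(\[O-])N1C(=O)OC[C@@H]1Cc1ccccc1.[Na+] | intermediate
22 | (4S)-4-benzyl-3-[(2S)-5-methyl-2-(prop-1-en-2-yl)hex-4-enoyl]-1,3-oxazolidin-2-one | C=C(C)[C@H](CC=C(C)C)C(=O)N1C(=O)OC[C@@H]1Cc1ccccc1 | intermediate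
23 | (4S)-4-benzyl-3-{(2S)-2-[(3,3-dimethyloxiran-2-yl)methyl]-3-methylbut-3-enoyl}-1,3-oxazolidin-2-one (both oxirane epimers) | C=C(C)[C@H](CC1OC1(C)C)C(=O)N1C(=O)OC[C@@H]1Cc1ccccc1 | intermediate
24 | (2S)-5-methyl-2-(prop-1-en-2-yl)hexane-1,5-diol | C=C(C)[C@H](CCC(C)(C)O)CO | intermediate
25 | (5S)-5-(iodomethyl)-2,6-dimethylhept-6-en-2-ol | C=C(C)[C@H](CCC(C)(C)O)CI | intermediate
26 | triethyl{[(5S)-5-(iodomethyl)-2,6-dimethylhept-6-en-2-yl]oxy}silane | C=C(C)[C@H](CCC(C)(C)O[Si](CC)(CC)CC)CI | intermediate
27 | {(2S)-5-methyl-2-(prop-1-en-2-yl)-5-[(triethylsilyl)oxy]hexyl}zinc iodide | C=C(C)[C@H](CCC(C)(C)O[Si](CC)(CC)CC)C[Zn]I | intermediate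
28 | (2S)-7-(acetyloxy)-2-[4-(acetyloxy)-2-methoxyphenyl]-5-methoxy-8-{(2R)-5-methyl-2-(prop-1-en-2-yl)-5-[(triethylsilyl)oxy]hexyl}-2,3-dihydro-4H-chromen-4-one | C=C(C)[C@H](CCC(C)(C)O[Si](CC)(CC)CC)Cc1c(OC(C)=O)cc(OC)c2c1O[C@H](c1ccc(OC(C)=O)cc1OC)CC2=O | intermediate
29 | (2S)-7-(acetyloxy)-2-[4-(acetyloxy)-2-methoxyphenyl]-8-[(2R)-5-hydroxy-5-methyl-2-(prop-1-en-2-yl)hexyl]-5-methoxy-2,3-dihydro-4H-chromen-4-one | C=C(C)[C@H](CCC(C)(C)O)Cc1c(OC(C)=O)cc(OC)c2c1O[C@H](c1ccc(OC(C)=O)cc1OC)CC2=O | intermediate
30 | (2S)-7-hydroxy-2-(4-hydroxy-2-methoxyphenyl)-8-[(2R)-5-hydroxy-5-methyl-2-(prop-1-en-2-yl)hexyl]-5-methoxy-2,3-dihydro-4H-chromen-4-one | C=C(C)[C@H](CCC(C)(C)O)Cc1c(O)cc(OC)c2c1O[C@H](c1ccc(O)cc1OC)CC2=O | target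

Total step count: 17.
Longest linear sequence: 8 steps (for example steps 10–17; the ring A and ring B branches, steps 1–3 or 4–6 followed by 7–9, 16 and 17, are equally long).

Steps most likely to fail

Step 16. Oxidative addition at the C8–Br bond, flanked by O1 and the 7-acetoxy group, may be so slow that protodemetalation and β-hydride elimination of the alkyl partner and hydrodebromination of the arene take over. The fallback is a nickel-catalysed reductive cross-electrophile coupling that needs no preformed organometallic. It sets out from bromide 15 and iodide 26 (NiI2, 4,4'-di-tert-butyl-2,2'-bipyridine, Zn dust, NaI, pyridine, DMPU, 60 °C) and comes back to the route at 28. Nickel inserts more readily into hindered aryl bromides, and the alkyl partner enters as a radical that is less sensitive to crowding. This fallback makes no new compound (F0).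

Step 7. Partial ionisation of the benzylic alkoxyphosphonium ion may let substitution leak through a cation and erode the enantiomeric purity, and dehydration to the cinnamate may lower conversion. In the fallback the configuration at C2 is secured by catalyst control downstream instead of by inversion. It sets out from bromoflavanone 15 of insufficient enantiomeric purity, obtained by steps 7–9 as written. This material is submitted to kinetic resolution by asymmetric transfer hydrogenation (RuCl[(R,R)-TsDPEN](p-cymene), HCO2H–Et3N, rt, partial conversion). The catalyst that gives (4R)-carbinols should reduce the unwanted (2R)-antipode fast to the cis-configured (2R,4R)-7-(acetyloxy)-2-[4-(acetyloxy)-2-methoxyphenyl]-8-bromo-5-methoxy-3,4-dihydro-2H-chromen-4-ol F1, which is removed by chromatography. The unreacted, enantioenriched (2S)-ketone comes back to the route at 15.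

Step 9. Protonation at O1 and ionisation of the benzylic C2–O1 bond (racemisation, or fragmentation to phenol and cinnamic acid) may compete with a ring closure that the acetoxy and bromo substituents slow down. The fallback closes the same bond by a non-protic Vilsmeier–Haack-type amide activation. It sets out from acid 13, isolated after the TFA stage. The acid is condensed with dimethylamine (Me2NH 2 M in THF, EDC, HOBt, CH2Cl2, 0 °C) to (3S)-3-[3-(acetyloxy)-2-bromo-5-methoxyphenoxy]-3-[4-(acetyloxy)-2-methoxyphenyl]-N,N-dimethylpropanamide F2. Tf2O and 2-chloropyridine (CH2Cl2, −78 → 0 °C) then generate an O-triflyl iminium ion that C4a attacks, giving N-{(2S)-7-(acetyloxy)-2-[4-(acetyloxy)-2-methoxyphenyl]-8-bromo-5-methoxy-2,3-dihydro-4H-chromen-4-ylidene}-N-methylmethanaminium trifluoromethanesulfonate F3. Hydrolysis with aqueous NaHCO3 comes back to the route at 15.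

Further compounds
F0 | step 16 | none | none
F1 | step 7 | (2R,4R)-7-(acetyloxy)-2-[4-(acetyloxy)-2-methoxyphenyl]-8-bromo-5-methoxy-3,4-dihydro-2H-chromen-4-ol | CC(=O)Oc1cc(OC)c2c(c1Br)O[C@@H](c1ccc(OC(C)=O)cc1OC)C[C@H]2O
F2 | step 9 | (3S)-3-[3-(acetyloxy)-2-bromo-5-methoxyphenoxy]-3-[4-(acetyloxy)-2-methoxyphenyl]-N,N-dimethylpropanamide | COc1cc(OC(C)=O)c(Br)c(O[C@H](c2ccc(OC(C)=O)cc2OC)CC(=O)N(C)C)c1
F3 | step 9 | N-{(2S)-7-(acetyloxy)-2-[4-(acetyloxy)-2-methoxyphenyl]-8-bromo-5-methoxy-2,3-dihydro-4H-chromen-4-ylidene}-N-methylmethanaminium trifluoromethanesulfonate | CC(=O)Oc1cc(OC)c2c(c1Br)O[C@H](c1ccc(OC(C)=O)cc1OC)CC2=[N+](C)C.[O-]S(=O)(=O)C(F)(F)F
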